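**Strategy.** Cembrane numbering is used: C1 carries the isopropyl group, C12 the methyl group, C11 the acetate. The oxolane ring (O, C1, C14, C13, C12) with its cis-disposed C2 and C11 is read as a 7-oxanorbornene that has lost the C2–C11 bond. A 3-silyloxyfuran (ring carbons C1, C2, C11, C12) therefore undergoes a catalytic enantioselective Diels–Alder reaction with an acrylimide as ethylene equivalent. This forms C1–C14 and C13–C12 and both tetrasubstituted ether stereocentres at once. Decarboxylation, then ozonolysis of the temporary C2=C11 bond, gives a C2 aldehyde and a C11 acid. Enantioselective ketone vinylation (C3–C4) and ring-closing metathesis (C9–C10) complete the macrocycle.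

Key step: step 4

Assumption: the facial senses quoted for the three ligand-controlled steps (4, 12, 15) are those expected from the closest published substrates; both mirror-image forms of each ligand are available, so the antipode is substituted should a step deliver the opposite sense.

**Step 1**
Reactants: 1 3-methylbutan-2-one; 2 ethyl (2S)-2-{[tert-butyl(dimethyl)silyl]oxy}propanoate
Product: 3 (2S)-2-{[tert-butyl(dimethyl)silyl]oxy}-6-methylheptane-3,5-dione
Conditions: 1 (2 equiv), LDA (2 equiv), THF, −78 °C; then 2, −78 → 0 °C; aq. NH4Cl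
Reagents that add atoms: none
Why: Crossed Claisen condensation, in which the kinetic methyl enolate of 1 is acylated by ester 2 and the second equivalent of enolate deprotonates the 1,3-diketone and drives the reaction; the lactate stereocentre is erased in step 3, so its integrity is irrelevant.

**Step 2**
Reactants: 3 (2S)-2-{[tert-butyl(dimethyl)silyl]oxy}-6-methylheptane-3,5-dione
Product: 4 2-methyl-5-(propan-2-yl)furan-3(2H)-one
Conditions: 2 M HCl, THF/MeOH, 40 °C
Reagents that add atoms: none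
Why: Acid removes the silyl ether, and the freed α′-hydroxy-1,3-diketone should cyclise onto the distal carbonyl and dehydrate (cyclodehydration to a 3(2H)-furanone).

**Step 3**
Reactants: 4 2-methyl-5-(propan-2-yl)furan-3(2H)-one
Product: 5 tert-butyl(dimethyl){[2-methyl-5-(propan-2-yl)furan-3-yl]oxy}silane
Conditions: TBSOTf, Et3N, CH2Cl2, 0 °C
Reagents that add atoms: tert-butyldimethylsilyl trifluoromethanesulfonate, CC(C)(C)[Si](C)(C)OS(=O)(=O)C(F)(F)F
Why: Enolisation toward the ring CH and O-silylation (silyl enol ether formation) should give the aromatic, electron-rich 3-silyloxyfuran.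

**Step 4**
Reactants: 5 tert-butyl(dimethyl){[2-methyl-5-(propan-2-yl)furan-3-yl]oxy}silane; 6 3-(prop-2-enoyl)-1,3-oxazolidin-2-one
Product: 7 3-{[(1S,2S,4S)-5-{[tert-butyl(dimethyl)silyl]oxy}-4-methyl-1-(propan-2-yl)-7-oxabicyclo[2.2.1]hept-5-en-2-yl]carbonyl}-1,3-oxazolidin-2-one (endo adduct)
Conditions: 5 (1.5 equiv), [Cu((S,S)-t-Bu-box)](SbF6)2 (10 mol%; t-Bu-box = 2,2'-(propane-2,2-diyl)bis(4-tert-butyl-4,5-dihydrooxazole)), CH2Cl2, −78 °C
Reagents that add atoms: none
Why: The dicationic bis(oxazoline) complex of divalent copper chelates both carbonyls of 6, and furan 5 adds across C1/C12 in an asynchronous endo [4+2] cycloaddition (lead bond C12–C13 from the carbon next to the silyloxy group, then C14–C1). The closest known reaction is the Diels–Alder addition of furan itself to the same imide under the same type of catalyst. The oxolane ring (O, C1, C14, C13, C12) and the cyclohexene ring (C1, C2, C11, C12, C13, C14) close together by suprafacial addition to both partners; in the stepwise limit the second bond is a 5-exo-trig closure of the copper enolate carbon C14 onto the oxocarbenium carbon C1. C1 and C12 arise cis because both new bonds form on one face of the planar furan, and their absolute sense should follow from the tert-butyl groups of the (S,S)-ligand, which shield one face of the s-cis imide, combined with the endo orientation; C14 is set endo but is only temporary. The step needs regioselectivity (the 3-silyloxy group makes C12 the nucleophilic terminus and places the acyl group on C14), endo selectivity (an exo adduct would lead to the mirror-image core after decarboxylation, but it is a separable diastereomer of 7) and facial selectivity (ligand).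

**Step 5**
Reactants: 7 3-{[(1S,2S,4S)-5-{[tert-butyl(dimethyl)silyl]oxy}-4-methyl-1-(propan-2-yl)-7-oxabicyclo[2.2.1]hept-5-en-2-yl]carbonyl}-1,3-oxazolidin-2-one
Product: 8 (1R,2S,4S)-4-methyl-5-oxo-1-(propan-2-yl)-7-oxabicyclo[2.2.1]heptane-2-carboxylic acid
Conditions: LiOH, H2O2, THF/H2O, 0 °C; Na2SO3; then 1 M HCl, rt
Reagents that add atoms: hydrogen peroxide, OO (as lithium hydroperoxide; supplies the carboxylic OH oxygen)
Why: Hydroperoxide should cleave the exocyclic imide carbonyl selectively (LiOOH hydrolysis of an N-acyloxazolidinone), and the acidic work-up hydrolyses the silyl enol ether to the ketone, after which cycloreversion is no longer possible.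

**Step 6**
Reactants: 8 (1R,2S,4S)-4-methyl-5-oxo-1-(propan-2-yl)-7-oxabicyclo[2.2.1]heptane-2-carboxylic acid
Product: 10 (1S,4R)-1-methyl-4-(propan-2-yl)-7-oxabicyclo[2.2.1]heptan-2-one, via Barton ester 9 (not isolated)
Conditions: 1-hydroxypyridine-2(1H)-thione, DCC, DMAP (cat.), CH2Cl2, 0 °C, dark; then t-BuSH, hν (tungsten lamp), PhH, rt
Reagents that add atoms: none
Why: Barton reductive decarboxylation, in which the thiohydroxamate ester fragments to the secondary C14 radical that abstracts hydrogen from the thiol, so that C13/C14 become the CH2–CH2 unit of a formal ethylene adduct; no stereocentre of the core is touched.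

**Step 7**
Reactants: 10 (1S,4R)-1-methyl-4-(propan-2-yl)-7-oxabicyclo[2.2.1]heptan-2-one
Product: 11 trimethyl{[(1S,4S)-1-methyl-4-(propan-2-yl)-7-oxabicyclo[2.2.1]hept-2-en-2-yl]oxy}silane
Conditions: LDA, TMSCl (internal quench), THF, −78 °C
Reagents that add atoms: chlorotrimethylsilane, C[Si](C)(C)Cl
Why: Kinetic enolisation at the only enolisable position (C2) with in situ O-silylation (silyl enol ether formation) should trap the enolate at −78 °C before it can expel the bridging oxygen.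

**Step 8**
Reactants: 11 trimethyl{[(1S,4S)-1-methyl-4-(propan-2-yl)-7-oxabicyclo[2.2.1]hept-2-en-2-yl]oxy}silane
Product: 12 (2S,5S)-5-formyl-2-methyl-5-(propan-2-yl)oxolane-2-carboxylic acid
Conditions: O3, CH2Cl2, −78 °C; Me2S; aqueous work-up
Reagents that add atoms: ozone, [O-][O+]=O
Why: Ozonolysis of the electron-rich enol ether cleaves the temporary C2=C11 bond into the C2 aldehyde and the C11 silyl ester (hydrolysed on work-up); both neighbouring centres are quaternary and cannot epimerise.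

**Step 9**
Reactants: 12 (2S,5S)-5-formyl-2-methyl-5-(propan-2-yl)oxolane-2-carboxylic acid
Product: 13 methyl (2S,5S)-5-formyl-2-methyl-5-(propan-2-yl)oxolane-2-carboxylate
Conditions: MeI, K2CO3, DMF, rt
Reagents that add atoms: iodomethane, CI
Why: SN2 O-alkylation of the carboxylate (esterification) masks the acid for the organometallic steps, while the non-enolisable aldehyde is inert.

**Step 10**
Reactants: 13 methyl (2S,5S)-5-formyl-2-methyl-5-(propan-2-yl)oxolane-2-carboxylate
Product: 14 methyl (2S,5S)-5-ethynyl-2-methyl-5-(propan-2-yl)oxolane-2-carboxylate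
Conditions: dimethyl (1-diazo-2-oxopropyl)phosphonate, K2CO3, MeOH, 0 °C → rt
Reagents that add atoms: dimethyl (1-diazo-2-oxopropyl)phosphonate, CC(=O)C(=[N+]=[N-])P(=O)(OC)OC
Why: Ohira–Bestmann homologation (Seyferth–Gilbert type) should convert the non-enolisable aldehyde into the terminal alkyne, the new carbon being C3.

**Step 11**
Reactants: 15 1,3-dithiane; 16 (2E)-1,4-dibromobut-2-ene
Product: 17 2-[(2E)-4-bromobut-2-en-1-yl]-1,3-dithiane
Conditions: 15, n-BuLi, THF, −30 °C; then added to 16 (3 equiv), THF, −78 °C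
Reagents that add atoms: none
Why: Corey–Seebach alkylation, in which the lithiated dithiane (C6) displaces one primary allylic bromide; inverse addition to excess 16 should limit double alkylation.

**Step 12**
Reactants: 17 2-[(2E)-4-bromobut-2-en-1-yl]-1,3-dithiane
Product: 18 2-[(2R)-2-methylbut-3-en-1-yl]-1,3-dithiane
Conditions: MeMgBr, CuBr·SMe2 (1 mol%), (R,R)-Taniaphos (1.2 mol%), CH2Cl2, −75 °C
Reagents that add atoms: methylmagnesium bromide, C[Mg]Br
Why: Copper-catalysed enantioselective allylic alkylation (SN2′) should deliver methyl to the γ-carbon, the chiral ferrocenyl diphosphine on copper setting the C8 stereocentre and the branched regiochemistry.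

**Step 13**
Reactants: 18 2-[(2R)-2-methylbut-3-en-1-yl]-1,3-dithiane; 19 2-methyloxirane (racemic)
Product: 20 1-{2-[(2R)-2-methylbut-3-en-1-yl]-1,3-dithian-2-yl}propan-2-ol (both carbinol epimers)
Conditions: n-BuLi, THF, −30 °C; then 19, −30 → 0 °C; aq. NH4Cl
Reagents that add atoms: none
Why: A second Corey–Seebach metalation and opening of the epoxide at its CH2 terminus install C5 and C4; the new carbinol centre is oxidised away in the next step.

**Step 14**
Reactants: 20 1-{2-[(2R)-2-methylbut-3-en-1-yl]-1,3-dithian-2-yl}propan-2-ol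
Product: 21 1-{2-[(2R)-2-methylbut-3-en-1-yl]-1,3-dithian-2-yl}propan-2-one
Conditions: (COCl)2, DMSO, CH2Cl2, −78 °C; Et3N
Reagents that add atoms: none
Why: Swern oxidation should give the methyl ketone without oxidising the thioacetal sulfur.

**Step 15**
Reactants: 14 methyl (2S,5S)-5-ethynyl-2-methyl-5-(propan-2-yl)oxolane-2-carboxylate; 21 1-{2-[(2R)-2-methylbut-3-en-1-yl]-1,3-dithian-2-yl}propan-2-one
Product: 24 methyl (2S,5S)-5-[(1E,3R)-3-hydroxy-3-methyl-4-{2-[(2R)-2-methylbut-3-en-1-yl]-1,3-dithian-2-yl}but-1-en-1-yl]-2-methyl-5-(propan-2-yl)oxolane-2-carboxylate, via alkenylzirconocene 22 (not isolated), via alkenylzinc 23 (not isolated)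
Conditions: 14, Cp2Zr(H)Cl, CH2Cl2, rt; Me2Zn, PhMe, −78 °C; then 21, Ti(OiPr)4, C2-symmetric bis(sulfonamide) diol ligand from trans-cyclohexane-1,2-diamine and 10-camphorsulfonyl chloride (10 mol%), rt
Reagents that add atoms: none
Why: Catalytic asymmetric vinylation of a ketone, in which syn-hydrozirconation and Zr-to-Zn transmetalation give the (E)-alkenylzinc and the titanium complex of the chiral ligand should direct its addition to the Si face of methyl ketone 21 (CH2-dithianyl as large, CH3 as small group), setting C4 (R) and the E-configured C2=C3 bond.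

**Step 16**
Reactants: 24 methyl (2S,5S)-5-[(1E,3R)-3-hydroxy-3-methyl-4-{2-[(2R)-2-methylbut-3-en-1-yl]-1,3-dithian-2-yl}but-1-en-1-yl]-2-methyl-5-(propan-2-yl)oxolane-2-carboxylate
Product: 26 1-[(2S,5S)-5-[(1E,3R)-3-hydroxy-3-methyl-4-{2-[(2R)-2-methylbut-3-en-1-yl]-1,3-dithian-2-yl}but-1-en-1-yl]-2-methyl-5-(propan-2-yl)oxolan-2-yl]prop-2-en-1-one, via Weinreb amide 25 (not isolated)
Conditions: MeNH(OMe)·HCl, i-PrMgCl, THF, −20 → 0 °C; then CH2=CHMgBr, 0 °C; quench into cold 1 M HCl
Reagents that add atoms: vinylmagnesium bromide, C=C[Mg]Br (N,O-dimethylhydroxylamine hydrochloride, CNOC.Cl, enters intermediate 25 only)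
Why: One-pot ester-to-ketone conversion through the N-methoxy-N-methylamide (Weinreb ketone synthesis), whose chelated tetrahedral adduct with the vinyl Grignard reagent should stop at the ketone stage; the tertiary alcohol is carried as its magnesium alkoxide.

**Step 17**
Reactants: 26 1-[(2S,5S)-5-[(1E,3R)-3-hydroxy-3-methyl-4-{2-[(2R)-2-methylbut-3-en-1-yl]-1,3-dithian-2-yl}but-1-en-1-yl]-2-methyl-5-(propan-2-yl)oxolan-2-yl]prop-2-en-1-one
Product: 27 (1R)-1-[(2S,5S)-5-[(1E,3R)-3-hydroxy-3-methyl-4-{2-[(2R)-2-methylbut-3-en-1-yl]-1,3-dithian-2-yl}but-1-en-1-yl]-2-methyl-5-(propan-2-yl)oxolan-2-yl]prop-2-en-1-ol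
Conditions: Zn(BH4)2, Et2O, −30 °C
Reagents that add atoms: none
Why: Chelation-controlled (Cram chelate) 1,2-reduction, in which zinc bridges the ketone oxygen and the oxolane oxygen and hydride should attack the face bearing the C12 methyl group, away from the ring CH2, giving the (11R) alcohol anti to the ring oxygen.

**Step 18**
Reactants: 27 (1R)-1-[(2S,5S)-5-[(1E,3R)-3-hydroxy-3-methyl-4-{2-[(2R)-2-methylbut-3-en-1-yl]-1,3-dithian-2-yl}but-1-en-1-yl]-2-methyl-5-(propan-2-yl)oxolan-2-yl]prop-2-en-1-ol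
Product: 28 (1R)-1-[(2S,5S)-5-[(1E,3R)-3-hydroxy-3-methyl-4-{2-[(2R)-2-methylbut-3-en-1-yl]-1,3-dithian-2-yl}but-1-en-1-yl]-2-methyl-5-(propan-2-yl)oxolan-2-yl]prop-2-en-1-yl acetate
Conditions: Ac2O, pyridine, DMAP (cat.), CH2Cl2, 0 °C
Reagents that add atoms: acetic anhydride, CC(=O)OC(C)=O
Why: Acylation of the secondary allylic alcohol; the tertiary C4 alcohol is too hindered to react under these conditions.

**Step 19**
Reactants: 28 (1R)-1-[(2S,5S)-5-[(1E,3R)-3-hydroxy-3-methyl-4-{2-[(2R)-2-methylbut-3-en-1-yl]-1,3-dithian-2-yl}but-1-en-1-yl]-2-methyl-5-(propan-2-yl)oxolan-2-yl]prop-2-en-1-yl acetate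
Product: 29 (1R)-1-[(2S,5S)-5-[(1E,3R,7R)-3-hydroxy-3,7-dimethyl-5-oxonona-1,8-dien-1-yl]-2-methyl-5-(propan-2-yl)oxolan-2-yl]prop-2-en-1-yl acetate
Conditions: MeI, CaCO3, MeCN/H2O (9:1), 45 °C
Reagents that add atoms: water, O
Why: S-Methylation of the thioacetal and hydrolysis (alkylative dethioacetalisation) should unmask the C6 ketone under near-neutral conditions that spare the β-hydroxy ketone, the acetate and the alkenes.

**Step 20**
Reactants: 29 (1R)-1-[(2S,5S)-5-[(1E,3R,7R)-3-hydroxy-3,7-dimethyl-5-oxonona-1,8-dien-1-yl]-2-methyl-5-(propan-2-yl)oxolan-2-yl]prop-2-en-1-yl acetate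
Product: 30 (1S,2E,4R,8R,11R,12S)-4-hydroxy-4,8,12-trimethyl-6-oxo-1-(propan-2-yl)-15-oxabicyclo[10.2.1]pentadeca-2,9-dien-11-yl acetate (9E/9Z mixture)
Conditions: second-generation Grubbs catalyst RuCl2(=CHPh)(H2IMes)(PCy3) (10 mol%), CH2Cl2 (1 mM), reflux
Reagents that add atoms: none
Why: Ring-closing metathesis of the two monosubstituted alkenes should close the 14-membered carbocycle at C9=C10 with loss of ethene, while the trans C2=C3 bond, flanked by two fully substituted carbons, should stay out of the reaction.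

**Step 21**
Reactants: 30 (1S,2E,4R,8R,11R,12S)-4-hydroxy-4,8,12-trimethyl-6-oxo-1-(propan-2-yl)-15-oxabicyclo[10.2.1]pentadeca-2,9-dien-11-yl acetate
Product: 31 CNP0131678.1, (1S,2E,4R,8S,11R,12S)-4-hydroxy-4,8,12-trimethyl-6-oxo-1-(propan-2-yl)-15-oxabicyclo[10.2.1]pentadec-2-en-11-yl acetate
Conditions: KO2C–N=N–CO2K, AcOH, MeOH, 0 °C → rt
Reagents that add atoms: none
Why: Diimide reduction is governed by steric access and should saturate only the C9=C10 bond, leaving the encumbered C2=C3 alkene, the ketone and the acetate untouched.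

**Compound list**

1 | 3-methylbutan-2-one | CC(=O)C(C)C | starting material
2 | ethyl (2S)-2-{[tert-butyl(dimethyl)silyl]oxy}propanoate | CCOC(=O)[C@H](C)O[Si](C)(C)C(C)(C)C | starting material
3 | (2S)-2-{[tert-butyl(dimethyl)silyl]oxy}-6-methylheptane-3,5-dione | CC(C)C(=O)CC(=O)[C@H](C)O[Si](C)(C)C(C)(C)C | intermediate
4 | 2-methyl-5-(propan-2-yl)furan-3(2H)-one (racemic at C2) | CC1OC(C(C)C)=CC1=O | intermediate
5 | tert-butyl(dimethyl){[2-methyl-5-(propan-2-yl)furan-3-yl]oxy}silane | CC1=C(O[Si](C)(C)C(C)(C)C)C=C(C(C)C)O1 | intermediate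
6 | 3-(prop-2-enoyl)-1,3-oxazolidin-2-one | C=CC(=O)N1CCOC1=O | starting material
7 | 3-{[(1S,2S,4S)-5-{[tert-butyl(dimethyl)silyl]oxy}-4-methyl-1-(propan-2-yl)-7-oxabicyclo[2.2.1]hept-5-en-2-yl]carbonyl}-1,3-oxazolidin-2-one (endo) | CC(C)(C)[Si](C)(C)OC1=C[C@@]2(C(C)C)[C@@H](C(=O)N3CCOC3=O)C[C@]1(C)O2 | intermediate
8 | (1R,2S,4S)-4-methyl-5-oxo-1-(propan-2-yl)-7-oxabicyclo[2.2.1]heptane-2-carboxylic acid | O=C1C[C@@]2(C(C)C)[C@@H](C(=O)O)C[C@]1(C)O2 | intermediate
9 | 2-thioxopyridin-1(2H)-yl (1R,2S,4S)-4-methyl-5-oxo-1-(propan-2-yl)-7-oxabicyclo[2.2.1]heptane-2-carboxylate (Barton ester) | O=C1C[C@@]2(C(C)C)[C@@H](C(=O)ON3C=CC=CC3=S)C[C@]1(C)O2 | intermediate (not isolated)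
10 | (1S,4R)-1-methyl-4-(propan-2-yl)-7-oxabicyclo[2.2.1]heptan-2-one | O=C1C[C@@]2(C(C)C)CC[C@]1(C)O2 | intermediate
11 | trimethyl{[(1S,4S)-1-methyl-4-(propan-2-yl)-7-oxabicyclo[2.2.1]hept-2-en-2-yl]oxy}silane | C[Si](C)(C)OC1=C[C@@]2(C(C)C)CC[C@]1(C)O2 | intermediate
12 | (2S,5S)-5-formyl-2-methyl-5-(propan-2-yl)oxolane-2-carboxylic acid | O=C[C@@]1(C(C)C)CC[C@@](C)(C(=O)O)O1 | intermediate
13 | methyl (2S,5S)-5-formyl-2-methyl-5-(propan-2-yl)oxolane-2-carboxylate | O=C[C@@]1(C(C)C)CC[C@@](C)(C(=O)OC)O1 | intermediate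
14 | methyl (2S,5S)-5-ethynyl-2-methyl-5-(propan-2-yl)oxolane-2-carboxylate | C#C[C@@]1(C(C)C)CC[C@@](C)(C(=O)OC)O1 | intermediate
15 | 1,3-dithiane | C1CSCSC1 | starting material
16 | (2E)-1,4-dibromobut-2-ene | BrC/C=C/CBr | starting material
17 | 2-[(2E)-4-bromobut-2-en-1-yl]-1,3-dithiane | BrC/C=C/CC1SCCCS1 | intermediate
18 | 2-[(2R)-2-methylbut-3-en-1-yl]-1,3-dithiane | C=C[C@H](C)CC1SCCCS1 | intermediate
19 | 2-methyloxirane (racemic) | CC1CO1 | starting material
20 | 1-{2-[(2R)-2-methylbut-3-en-1-yl]-1,3-dithian-2-yl}propan-2-ol (both carbinol epimers) | C=C[C@H](C)CC1(CC(C)O)SCCCS1 | intermediate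
21 | 1-{2-[(2R)-2-methylbut-3-en-1-yl]-1,3-dithian-2-yl}propan-2-one | C=C[C@H](C)CC1(CC(C)=O)SCCCS1 | intermediate
22 | chlorido{(E)-2-[(2S,5S)-5-(methoxycarbonyl)-5-methyl-2-(propan-2-yl)oxolan-2-yl]ethenyl}zirconocene | Cl[Zr](C1C=CC=C1)(C1C=CC=C1)/C=C/[C@@]2(C(C)C)CC[C@@](C)(C(=O)OC)O2 | intermediate (not isolated)
23 | {(E)-2-[(2S,5S)-5-(methoxycarbonyl)-5-methyl-2-(propan-2-yl)oxolan-2-yl]ethenyl}(methyl)zinc | C[Zn]/C=C/[C@@]1(C(C)C)CC[C@@](C)(C(=O)OC)O1 | intermediate (not isolated)
24 | methyl (2S,5S)-5-[(1E,3R)-3-hydroxy-3-methyl-4-{2-[(2R)-2-methylbut-3-en-1-yl]-1,3-dithian-2-yl}but-1-en-1-yl]-2-methyl-5-(propan-2-yl)oxolane-2-carboxylate | C=C[C@H](C)CC1(SCCCS1)C[C@@](C)(O)/C=C/[C@@]2(C(C)C)CC[C@@](C)(C(=O)OC)O2 | intermediate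
25 | (2S,5S)-5-[(1E,3R)-3-hydroxy-3-methyl-4-{2-[(2R)-2-methylbut-3-en-1-yl]-1,3-dithian-2-yl}but-1-en-1-yl]-N-methoxy-N,2-dimethyl-5-(propan-2-yl)oxolane-2-carboxamide | C=C[C@H](C)CC1(SCCCS1)C[C@@](C)(O)/C=C/[C@@]2(C(C)C)CC[C@@](C)(C(=O)N(C)OC)O2 | intermediate (not isolated)
26 | 1-[(2S,5S)-5-[(1E,3R)-3-hydroxy-3-methyl-4-{2-[(2R)-2-methylbut-3-en-1-yl]-1,3-dithian-2-yl}but-1-en-1-yl]-2-methyl-5-(propan-2-yl)oxolan-2-yl]prop-2-en-1-one | C=C[C@H](C)CC1(SCCCS1)C[C@@](C)(O)/C=C/[C@@]2(C(C)C)CC[C@@](C)(C(=O)C=C)O2 | intermediate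
27 | (1R)-1-[(2S,5S)-5-[(1E,3R)-3-hydroxy-3-methyl-4-{2-[(2R)-2-methylbut-3-en-1-yl]-1,3-dithian-2-yl}but-1-en-1-yl]-2-methyl-5-(propan-2-yl)oxolan-2-yl]prop-2-en-1-ol | C=C[C@H](C)CC1(SCCCS1)C[C@@](C)(O)/C=C/[C@@]2(C(C)C)CC[C@@](C)([C@H](O)C=C)O2 | intermediate
28 | (1R)-1-[(2S,5S)-5-[(1E,3R)-3-hydroxy-3-methyl-4-{2-[(2R)-2-methylbut-3-en-1-yl]-1,3-dithian-2-yl}but-1-en-1-yl]-2-methyl-5-(propan-2-yl)oxolan-2-yl]prop-2-en-1-yl acetate | C=C[C@H](C)CC1(SCCCS1)C[C@@](C)(O)/C=C/[C@@]2(C(C)C)CC[C@@](C)([C@H](OC(C)=O)C=C)O2 | intermediate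
29 | (1R)-1-[(2S,5S)-5-[(1E,3R,7R)-3-hydroxy-3,7-dimethyl-5-oxonona-1,8-dien-1-yl]-2-methyl-5-(propan-2-yl)oxolan-2-yl]prop-2-en-1-yl acetate | C=C[C@H](C)CC(=O)C[C@@](C)(O)/C=C/[C@@]1(C(C)C)CC[C@@](C)([C@H](OC(C)=O)C=C)O1 | intermediate
30 | (1S,2E,4R,8R,11R,12S)-4-hydroxy-4,8,12-trimethyl-6-oxo-1-(propan-2-yl)-15-oxabicyclo[10.2.1]pentadeca-2,9-dien-11-yl acetate (9E/9Z mixture) | CC(=O)O[C@@H]1C=C[C@H](C)CC(=O)C[C@@](C)(O)/C=C/[C@@]2(C(C)C)CC[C@]1(C)O2 | intermediate
31 | CNP0131678.1, (1S,2E,4R,8S,11R,12S)-4-hydroxy-4,8,12-trimethyl-6-oxo-1-(propan-2-yl)-15-oxabicyclo[10.2.1]pentadec-2-en-11-yl acetate | CC(=O)O[C@@H]1CC[C@H](C)CC(=O)C[C@@](C)(O)/C=C/[C@@]2(C(C)C)CC[C@]1(C)O2 | target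

**Step count and risks**

Total step count: 21. Longest linear sequence: 17 steps (steps 1–10 and 15–21); the side-chain ketone 21 takes 4 steps (11–14).

Steps most likely to fail:

1. Step 4 (key cycloaddition). Silyl transfer may stop the process at the open-chain Mukaiyama–Michael stage, the Lewis acid may open the oxygen bridge, or endo and facial control may be poor. The fallback sets out from 5 and returns at 12. Furan 5 is heated with phenyl vinyl sulfone (PhMe, 60 °C, no catalyst) to give the racemic sulfonyl cycloadduct F1; in the racemic mode regiochemistry and endo/exo selectivity no longer matter. Reductive desulfonylation (6% Na(Hg), Na2HPO4, MeOH, −20 °C) gives the racemic silyl enol ether F2. Ozonolysis (O3, CH2Cl2, −78 °C; Me2S) gives the racemic cis aldehyde acid F3. Crystallisation of the 1-phenylethylammonium salt F4 and acidification return enantiopure 12; the enantiomer of the amine is chosen so that the salt of the (2S,5S) acid is the less soluble one.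

2. Step 15 (ketone vinylation). Enantioface discrimination at C4 may be insufficient for this dialkyl ketone, methyl transfer from zinc may compete, or the thioacetal sulfur may interfere with the titanium catalyst. The fallback sets out from 14 and 21 and returns at 24. The bromomagnesium acetylide of 14 (i-PrMgCl, THF, 0 °C) is added to 21 in the presence of LaCl3·2LiCl to give the propargylic alcohol F5 as a mixture of C4 epimers. Trans-selective reduction of the propargylic alcohol (aqueous CrSO4, DMF; divalent chromium) gives 24 together with its C4 epimer F6, and the two diastereomers are separated by chromatography.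

3. Step 20 (macrocyclisation). Oligomerisation may dominate, or a ruthenium carbene formed at the C10 vinyl group may close onto the nearby C2=C3 bond and cut off the side chain. The fallback sets out from 26 and returns at 30. The ring is closed at the enone stage with the second-generation Hoveyda–Grubbs catalyst RuCl2(=CH-2-(i-PrO)C6H4)(H2IMes) (PhMe, 80 °C, 1 mM), where only the C9 vinyl group can carry the carbene, to give the macrocyclic (9E)-enone F7. Chelation-controlled reduction (Zn(BH4)2, Et2O, −30 °C) gives the (11R) allylic alcohol F8, acetylation (Ac2O, pyridine) gives F9, and MeI/CaCO3 in aqueous MeCN removes the thioacetal to give 30 as its 9E isomer.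

Further compounds
F1 | step 4 | racemic tert-butyl(dimethyl){[1-methyl-5-(phenylsulfonyl)-4-(propan-2-yl)-7-oxabicyclo[2.2.1]hept-2-en-2-yl]oxy}silane | CC(C)(C)[Si](C)(C)OC1=CC2(C(C)C)C(S(=O)(=O)c3ccccc3)CC1(C)O2
F2 | step 4 | racemic tert-butyl(dimethyl){[1-methyl-4-(propan-2-yl)-7-oxabicyclo[2.2.1]hept-2-en-2-yl]oxy}silane | CC(C)(C)[Si](C)(C)OC1=CC2(C(C)C)CCC1(C)O2
F3 | step 4 | racemic cis-5-formyl-2-methyl-5-(propan-2-yl)oxolane-2-carboxylic acid | O=CC1(C(C)C)CCC(C)(C(=O)O)O1
F4 | step 4 | 1-phenylethanaminium (2S,5S)-5-formyl-2-methyl-5-(propan-2-yl)oxolane-2-carboxylate (one enantiomer of the amine, drawn without its configuration) | CC([NH3+])c1ccccc1.O=C[C@@]1(C(C)C)CC[C@@](C)(C(=O)[O-])O1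
F5 | step 15 | methyl (2S,5S)-5-(3-hydroxy-3-methyl-4-{2-[(2R)-2-methylbut-3-en-1-yl]-1,3-dithian-2-yl}but-1-yn-1-yl)-2-methyl-5-(propan-2-yl)oxolane-2-carboxylate (C4 epimers) | C=C[C@H](C)CC1(SCCCS1)CC(C)(O)C#C[C@@]2(C(C)C)CC[C@@](C)(C(=O)OC)O2
F6 | step 15 | methyl (2S,5S)-5-[(1E,3S)-3-hydroxy-3-methyl-4-{2-[(2R)-2-methylbut-3-en-1-yl]-1,3-dithian-2-yl}but-1-en-1-yl]-2-methyl-5-(propan-2-yl)oxolane-2-carboxylate (C4 epimer of 24) | C=C[C@H](C)CC1(SCCCS1)C[C@](C)(O)/C=C/[C@@]2(C(C)C)CC[C@@](C)(C(=O)OC)O2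
F7 | step 20 | macrocyclic (9E)-enone: 11-oxo-9,10-didehydro analogue of the target skeleton with C6 as its 1,3-dithiane and C4 hydroxyl free | O=C1/C=C/[C@H](C)CC3(SCCCS3)C[C@@](C)(O)/C=C/[C@@]2(C(C)C)CC[C@]1(C)O2
F8 | step 20 | (11R) macrocyclic allylic alcohol from F7 (C6 dithiane) | O[C@@H]1/C=C/[C@H](C)CC3(SCCCS3)C[C@@](C)(O)/C=C/[C@@]2(C(C)C)CC[C@]1(C)O2
F9 | step 20 | C11 acetate of F8 (C6 dithiane) | CC(=O)O[C@@H]1/C=C/[C@H](C)CC3(SCCCS3)C[C@@](C)(O)/C=C/[C@@]2(C(C)C)CC[C@]1(C)O2
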